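## Retrosynthetic overview

1. Target 27 ⇐ MnO2 oxidation of the C5 allylic carbinol 26 ⇐ desilylation of 25.
2. 25 ⇐ carbonyl-forming Grob fragmentation: an alkenyl-cerium (C13–C15) adds to the β-mesyloxy cyclohexanone 19, and ring opening gives the C12 enone and the 6Z olefin in one step.
3. 19 ⇐ chiral lithium amide removes one of the two enantiotopic α-protons of meso cis-2,6-dimethylcyclohexanone 3 (from hydrogenation of 2,6-xylenol 1); aldol with aldehyde 16 and cold mesylation follow. This sets C11.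
4. 16 ⇐ Zr-catalysed carboalumination of alkyne ester 13 and Ni-catalysed coupling with benzyl chloride 9 (sets 2E); 9 ⇐ ortho-lithiation of silylated 4-methoxy-3-methylphenol 4.
5. Rings: no ring is built. The arene is bought; the cyclohexanone ring from 1 is a temporary ring, opened in the fragmentation.

Assumption: lithium (R,R)-bis(1-phenylethyl)amide is taken to select between the enantiotopic axial α-protons of 3 in the same sense as with 4-tert-butylcyclohexanone; if the sense is opposite, the (S,S)-amide is used and nothing else changes.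

Abbreviations: Ar = 2-methoxy-3-methyl-5-(triisopropylsilyloxy)phenyl; TBS = tert-butyldimethylsilyl; TIPS = triisopropylsilyl; TMS = trimethylsilyl; Ms = methanesulfonyl. Aldehyde 16 is racemic, so 18, 19, 24, 25 and 26 are mixtures of epimers at the silyloxy/hydroxy carbon (C5 of the target); this centre becomes the C5 ketone in the last step.

## Route

Step 1
Reactants: 1 2,6-dimethylphenol
Product: 3 cis-2,6-dimethylcyclohexan-1-one (meso; 2R,6S), via enol 2 (not isolated)
Conditions: H2 (5 bar), Pd/C, cyclohexane, 100 °C; then NaOMe (cat.), MeOH, 23 °C; cis isomer separated by spinning-band distillation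
Reagents that add atoms: none
Why: Catalytic arene hydrogenation of a phenol on palladium stops at the hindered ketone after enol–keto tautomerisation, and base equilibration favours the diequatorial cis (meso) isomer.

Step 2
Reactants: 4 4-methoxy-3-methylphenol
Product: 5 (4-methoxy-3-methylphenoxy)triisopropylsilane
Conditions: iPr3SiCl, imidazole, DMF, 23 °C
Reagents that add atoms: triisopropylsilyl chloride, CC(C)[Si](Cl)(C(C)C)C(C)C
Why: Standard phenol silylation; the bulky TIPS ether shields its own ortho positions from lithiation and survives organometallic steps.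

Step 3
Reactants: 5 (4-methoxy-3-methylphenoxy)triisopropylsilane
Product: 9 [3-(chloromethyl)-4-methoxy-5-methylphenoxy]triisopropylsilane (ArCH2Cl), via aryllithium 6 (not isolated), via lithium benzyl alkoxide 7 (not isolated), via benzyl mesylate 8 (not isolated)
Conditions: n-BuLi, TMEDA, Et2O, 0 → 23 °C; CH2O (gas), −78 → 0 °C; MsCl, THF, 0 → 23 °C
Reagents that add atoms: formaldehyde, C=O; methanesulfonyl chloride, CS(=O)(=O)Cl
Why: Directed ortho-metalation by the methoxy group at its only free ortho position, hydroxymethylation, then mesylation of the alkoxide and SN2 displacement of the electron-rich benzylic mesylate by the chloride released.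

Step 4
Reactants: 10 ethyl 2-[(tert-butyldimethylsilyl)oxy]acetate; 11 3-bromoprop-1-yne
Product: 13 ethyl 2-[(tert-butyldimethylsilyl)oxy]pent-4-ynoate (racemic), via lithium ester enolate 12 (not isolated)
Conditions: LiN(iPr)2, THF, −78 °C; 11, DMPU, −78 → −30 °C
Reagents that add atoms: none
Why: Ester enolate alkylation (SN2) with a reactive propargylic bromide, kept cold so that silyl migration in the α-silyloxy enolate does not compete.

Step 5
Reactants: 13 ethyl 2-[(tert-butyldimethylsilyl)oxy]pent-4-ynoate; 9 ArCH2Cl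
Product: 15 ethyl (4E)-6-Ar-2-[(tert-butyldimethylsilyl)oxy]-4-methylhex-4-enoate (racemic), via alkenylalane 14 (not isolated)
Conditions: AlMe3, Cp2ZrCl2 (10 mol %), H2O (promoter), CH2Cl2, −30 °C; then 9, NiCl2(PPh3)2 (5 mol %) pre-reduced with n-BuLi (10 mol %) to zerovalent nickel, THF, 23 °C
Reagents that add atoms: trimethylaluminium, C[Al](C)C
Why: Negishi zirconium-catalysed carboalumination adds Me and Al syn across the terminal alkyne, and nickel-catalysed alkenylalane–benzyl chloride cross-coupling proceeds with retention, so ArCH2 ends cis to the methyl (2E of the target).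

Step 6
Reactants: 15 ethyl (4E)-6-Ar-2-[(tert-butyldimethylsilyl)oxy]-4-methylhex-4-enoate
Product: 16 (4E)-6-Ar-2-[(tert-butyldimethylsilyl)oxy]-4-methylhex-4-enal (racemic)
Conditions: iBu2AlH, CH2Cl2, −78 °C
Reagents that add atoms: none
Why: Partial ester reduction; the α-silyloxy ester gives a tetrahedral aluminate that is stable at −78 °C and releases the aldehyde only on work-up.

Step 7 (key step)
Reactants: 3 cis-2,6-dimethylcyclohexan-1-one; 16 (4E)-6-Ar-2-[(tert-butyldimethylsilyl)oxy]-4-methylhex-4-enal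
Product: 19 (2S,6R)-2-{(1R,4E)-6-Ar-2-[(tert-butyldimethylsilyl)oxy]-1-(methanesulfonyloxy)-4-methylhex-4-en-1-yl}-2,6-dimethylcyclohexan-1-one, via lithium enolate 17 (not isolated), via lithium aldolate 18 (not isolated)
Conditions: (R,R)-bis(1-phenylethyl)amine hydrochloride, n-BuLi (2 equiv), THF, −78 °C; 3, −78 °C; 16, −78 °C; MsCl, Et3N, −78 → −40 °C
Reagents that add atoms: methanesulfonyl chloride, CS(=O)(=O)Cl
Why: Enantioselective deprotonation by the chiral lithium amide–LiCl base removes one of the two enantiotopic axial α-protons of meso 3 and leaves the future C11 as R; the tetrasubstituted enolate then undergoes aldol addition through a Zimmerman–Traxler chair (ring CH2 anti to the new oxygen, attack anti to the remaining methyl), and the aldolate is sulfonylated cold before retro-aldol or silyl migration can occur.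

Step 8
Reactants: 20 trimethyl[(2-methylbut-3-yn-2-yl)oxy]silane
Product: 21 (E)-tributyl[3-methyl-3-(trimethylsilyloxy)but-1-en-1-yl]stannane
Conditions: Bu3SnH, PdCl2(PPh3)2 (2 mol %), THF, 23 °C
Reagents that add atoms: tributyltin hydride, CCCC[SnH](CCCC)CCCC
Why: Palladium-catalysed syn-hydrostannation of a terminal alkyne with a bulky propargylic substituent places tin at the terminus and gives the E-alkenylstannane.

Step 9
Reactants: 19 β-mesyloxy ketone; 21 (E)-tributyl[3-methyl-3-(trimethylsilyloxy)but-1-en-1-yl]stannane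
Product: 25 (2E,6Z,11R,13E)-1-Ar-5-[(tert-butyldimethylsilyl)oxy]-3,7,11,15-tetramethyl-15-(trimethylsilyloxy)hexadeca-2,6,13-trien-12-one, via alkenyllithium 22 (not isolated), via alkenylcerium dichloride 23 (not isolated), via tertiary alkoxide 24 (not isolated)
Conditions: n-BuLi, THF, −78 °C; CeCl3, −78 °C; 19, −78 °C; then −78 → 23 °C
Reagents that add atoms: none
Why: Tin–lithium exchange (retention) and transmetalation give a weakly basic organocerium that adds 1,2 to the hindered ketone without enolising C6; on warming the alkoxide undergoes Grob fragmentation with the ring C–C bond anti-periplanar to C–OMs, which forms the C12 enone and, from the aldol configuration of 19, only the 6Z olefin while C11 is untouched.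

Step 10
Reactants: 25 tris-silyl ether
Product: 26 (2E,6Z,11R,13E)-5,15-dihydroxy-1-(5-hydroxy-2-methoxy-3-methylphenyl)-3,7,11,15-tetramethylhexadeca-2,6,13-trien-12-one
Conditions: Bu4NF, AcOH (1:1), THF, 0 → 23 °C
Reagents that add atoms: none
Why: Fluoride-mediated desilylation of the aryl TIPS, tertiary TMS and secondary TBS ethers; acetic acid buffering keeps the medium non-basic so that C11 (α to the enone) does not epimerise.

Step 11
Reactants: 26 triol
Product: 27 (2E,6Z,11R,13E)-15-hydroxy-1-(5-hydroxy-2-methoxy-3-methylphenyl)-3,7,11,15-tetramethylhexadeca-2,6,13-triene-5,12-dione (CNP0243623.1)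
Conditions: MnO2 (activated, excess), CH2Cl2, 23 °C
Reagents that add atoms: none
Why: Chemoselective MnO2 oxidation of the only secondary allylic alcohol (C5) under neutral heterogeneous conditions, which leaves the tertiary alcohol, the 6Z geometry, the skipped C2 olefin and C11 unchanged.

## Compound list

1 | 2,6-dimethylphenol | Cc1cccc(C)c1O | starting material
2 | 2,6-dimethylcyclohex-1-en-1-ol | CC1CCCC(C)=C1O | intermediate
3 | cis-2,6-dimethylcyclohexan-1-one (meso; 2R,6S) | O=C1[C@H](C)CCC[C@@H]1C | intermediate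
4 | 4-methoxy-3-methylphenol | COc1ccc(O)cc1C | starting material
5 | (4-methoxy-3-methylphenoxy)triisopropylsilane | COc1ccc(O[Si](C(C)C)(C(C)C)C(C)C)cc1C | intermediate
6 | [2-methoxy-3-methyl-5-(triisopropylsilyloxy)phenyl]lithium | COc1c([Li])cc(O[Si](C(C)C)(C(C)C)C(C)C)cc1C | intermediate
7 | lithium [2-methoxy-3-methyl-5-(triisopropylsilyloxy)phenyl]methanolate | COc1c(CO[Li])cc(O[Si](C(C)C)(C(C)C)C(C)C)cc1C | intermediate
8 | [2-methoxy-3-methyl-5-(triisopropylsilyloxy)phenyl]methyl methanesulfonate | COc1c(COS(C)(=O)=O)cc(O[Si](C(C)C)(C(C)C)C(C)C)cc1C | intermediate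
9 | [3-(chloromethyl)-4-methoxy-5-methylphenoxy]triisopropylsilane | COc1c(CCl)cc(O[Si](C(C)C)(C(C)C)C(C)C)cc1C | intermediate
10 | ethyl 2-[(tert-butyldimethylsilyl)oxy]acetate | CCOC(=O)CO[Si](C)(C)C(C)(C)C | starting material
11 | 3-bromoprop-1-yne | C#CCBr | starting material
12 | lithium 1-ethoxy-2-[(tert-butyldimethylsilyl)oxy]ethen-1-olate | CCOC(O[Li])=CO[Si](C)(C)C(C)(C)C | intermediate
13 | ethyl 2-[(tert-butyldimethylsilyl)oxy]pent-4-ynoate (racemic) | CCOC(=O)C(CC#C)O[Si](C)(C)C(C)(C)C | intermediate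
14 | ethyl (4E)-2-[(tert-butyldimethylsilyl)oxy]-5-(dimethylalumanyl)-4-methylpent-4-enoate | CCOC(=O)C(O[Si](C)(C)C(C)(C)C)C/C(C)=C/[Al](C)C | intermediate
15 | ethyl (4E)-2-[(tert-butyldimethylsilyl)oxy]-6-[2-methoxy-3-methyl-5-(triisopropylsilyloxy)phenyl]-4-methylhex-4-enoate (racemic) | CCOC(=O)C(O[Si](C)(C)C(C)(C)C)C/C(C)=C/Cc1cc(O[Si](C(C)C)(C(C)C)C(C)C)cc(C)c1OC | intermediate
16 | (4E)-2-[(tert-butyldimethylsilyl)oxy]-6-[2-methoxy-3-methyl-5-(triisopropylsilyloxy)phenyl]-4-methylhex-4-enal (racemic) | O=CC(O[Si](C)(C)C(C)(C)C)C/C(C)=C/Cc1cc(O[Si](C(C)C)(C(C)C)C(C)C)cc(C)c1OC | intermediate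
17 | lithium (6R)-2,6-dimethylcyclohex-1-en-1-olate | C[C@@H]1CCCC(C)=C1O[Li] | intermediate
18 | lithium aldolate: (2S,6R)-2-[(1R,4E)-6-Ar-2-(TBS-oxy)-1-(lithiooxy)-4-methylhex-4-en-1-yl]-2,6-dimethylcyclohexan-1-one | C[C@@H]1CCC[C@@](C)([C@@H](O[Li])C(O[Si](C)(C)C(C)(C)C)C/C(C)=C/Cc2cc(O[Si](C(C)C)(C(C)C)C(C)C)cc(C)c2OC)C1=O | intermediate
19 | (2S,6R)-2-{(1R,4E)-2-[(tert-butyldimethylsilyl)oxy]-1-(methanesulfonyloxy)-6-[2-methoxy-3-methyl-5-(triisopropylsilyloxy)phenyl]-4-methylhex-4-en-1-yl}-2,6-dimethylcyclohexan-1-one | C[C@@H]1CCC[C@@](C)([C@@H](OS(C)(=O)=O)C(O[Si](C)(C)C(C)(C)C)C/C(C)=C/Cc2cc(O[Si](C(C)C)(C(C)C)C(C)C)cc(C)c2OC)C1=O | intermediate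
20 | trimethyl[(2-methylbut-3-yn-2-yl)oxy]silane | C#CC(C)(C)O[Si](C)(C)C | starting material
21 | (E)-tributyl[3-methyl-3-(trimethylsilyloxy)but-1-en-1-yl]stannane | CCCC[Sn](CCCC)(CCCC)/C=C/C(C)(C)O[Si](C)(C)C | intermediate
22 | (E)-[3-methyl-3-(trimethylsilyloxy)but-1-en-1-yl]lithium | [Li]/C=C/C(C)(C)O[Si](C)(C)C | intermediate
23 | (E)-dichloro[3-methyl-3-(trimethylsilyloxy)but-1-en-1-yl]cerium | Cl[Ce](Cl)/C=C/C(C)(C)O[Si](C)(C)C | intermediate
24 | tertiary (dichlorocerium) alkoxide formed by addition of 23 to the ketone of 19 (carbinol centre unassigned) | C[C@@H]1CCC[C@@](C)([C@@H](OS(C)(=O)=O)C(O[Si](C)(C)C(C)(C)C)C/C(C)=C/Cc2cc(O[Si](C(C)C)(C(C)C)C(C)C)cc(C)c2OC)C1(O[Ce](Cl)Cl)/C=C/C(C)(C)O[Si](C)(C)C | intermediate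
25 | (2E,6Z,11R,13E)-5-[(tert-butyldimethylsilyl)oxy]-1-[2-methoxy-3-methyl-5-(triisopropylsilyloxy)phenyl]-3,7,11,15-tetramethyl-15-(trimethylsilyloxy)hexadeca-2,6,13-trien-12-one | COc1c(C)cc(O[Si](C(C)C)(C(C)C)C(C)C)cc1C/C=C(\C)CC(O[Si](C)(C)C(C)(C)C)/C=C(/C)CCC[C@@H](C)C(=O)/C=C/C(C)(C)O[Si](C)(C)C | intermediate
26 | (2E,6Z,11R,13E)-5,15-dihydroxy-1-(5-hydroxy-2-methoxy-3-methylphenyl)-3,7,11,15-tetramethylhexadeca-2,6,13-trien-12-one | COc1c(C)cc(O)cc1C/C=C(\C)CC(O)/C=C(/C)CCC[C@@H](C)C(=O)/C=C/C(C)(C)O | intermediate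
27 | (2E,6Z,11R,13E)-15-hydroxy-1-(5-hydroxy-2-methoxy-3-methylphenyl)-3,7,11,15-tetramethylhexadeca-2,6,13-triene-5,12-dione | COc1c(C)cc(O)cc1C/C=C(\C)CC(=O)/C=C(/C)CCC[C@@H](C)C(=O)/C=C/C(C)(C)O | target

## Step count and risks

Total steps: 11. Longest linear sequence: 8 steps (4 → 5 → 9 → 15 → 16 → 19 → 25 → 26 → 27; steps 2, 3, 5, 6, 7, 9, 10, 11).

Most likely to fail, first: step 7. The enantioselectivity with an aldehyde quench may be only about 80–90 % ee. The aldol diastereoselectivity at the quaternary carbon and carbinol decides 6Z against 6E after fragmentation. The hindered aldolate can revert or shift its TBS group before it is mesylated. The fallback separates these events and sets out from 3. Deprotonation with the same lithium amide in the presence of Me3SiCl (in situ quench, −78 °C) gives trimethyl{[(6R)-2,6-dimethylcyclohex-1-en-1-yl]oxy}silane F1, which is distilled and its ee measured. MeLi (THF, 0 °C) releases amine-free enolate 17, and aldol addition to 16 at −78 °C is quenched cold with AcOH. The β-hydroxy ketone (2S,6R)-2-{(1R,4E)-6-Ar-2-[(tert-butyldimethylsilyl)oxy]-1-hydroxy-4-methylhex-4-en-1-yl}-2,6-dimethylcyclohexan-1-one F2 is isolated and freed from the minor aldol diastereomer by chromatography. MsCl/Et3N/DMAP then gives 19, where the fallback comes back to the route.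

Second: step 9. The ketone of 19 is flanked by a quaternary and a tertiary carbon, so addition may be slow. The enone released on warming can take up a second equivalent of the organocerium, so only about 1.1 equiv is used. The fallback changes the trigger to hydride and sets out from 19. LiAlH4 (THF, 0 → 40 °C) reduces the ketone, the alkoxide fragments in the same anti-periplanar way, and the aldehyde set free is reduced at once to (2R,6Z,10E)-12-Ar-8-[(tert-butyldimethylsilyl)oxy]-2,6,10-trimethyldodeca-6,10-dien-1-ol F3. Dess–Martin periodinane/NaHCO3 gives (2R,6Z,10E)-12-Ar-8-[(tert-butyldimethylsilyl)oxy]-2,6,10-trimethyldodeca-6,10-dienal F4. Alkenyllithium 22 adds at −78 °C to give (2E,6Z,11R,13E)-1-Ar-5-[(tert-butyldimethylsilyl)oxy]-3,7,11,15-tetramethyl-15-(trimethylsilyloxy)hexadeca-2,6,13-trien-12-ol F5. A second Dess–Martin oxidation gives 25, where the fallback comes back to the route.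

Third: step 11. Activated MnO2 may attack the free, electron-rich phenol (phenoxy-radical coupling or quinone formation) while it oxidises the C5 carbinol. The fallback oxidises with the phenol still masked and sets out from 25. HF·pyridine (pyridine, THF, 0 °C) removes only the alkyl TBS and TMS ethers and gives (2E,6Z,11R,13E)-1-Ar-5,15-dihydroxy-3,7,11,15-tetramethylhexadeca-2,6,13-trien-12-one F6. Dess–Martin periodinane/NaHCO3 gives (2E,6Z,11R,13E)-1-Ar-15-hydroxy-3,7,11,15-tetramethylhexadeca-2,6,13-triene-5,12-dione F7. KHF2 in MeOH at 23 °C then cleaves the aryl TIPS ether under near-neutral conditions and gives 27, where the fallback comes back to the route.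

## Further compounds

F1 | step 7 | trimethyl{[(6R)-2,6-dimethylcyclohex-1-en-1-yl]oxy}silane | C[C@@H]1CCCC(C)=C1O[Si](C)(C)C
F2 | step 7 | (2S,6R)-2-{(1R,4E)-2-[(tert-butyldimethylsilyl)oxy]-1-hydroxy-6-[2-methoxy-3-methyl-5-(triisopropylsilyloxy)phenyl]-4-methylhex-4-en-1-yl}-2,6-dimethylcyclohexan-1-one | C[C@@H]1CCC[C@@](C)([C@@H](O)C(O[Si](C)(C)C(C)(C)C)C/C(C)=C/Cc2cc(O[Si](C(C)C)(C(C)C)C(C)C)cc(C)c2OC)C1=O
F3 | step 9 | (2R,6Z,10E)-8-[(tert-butyldimethylsilyl)oxy]-12-[2-methoxy-3-methyl-5-(triisopropylsilyloxy)phenyl]-2,6,10-trimethyldodeca-6,10-dien-1-ol | COc1c(C)cc(O[Si](C(C)C)(C(C)C)C(C)C)cc1C/C=C(\C)CC(O[Si](C)(C)C(C)(C)C)/C=C(/C)CCC[C@@H](C)CO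
F4 | step 9 | (2R,6Z,10E)-8-[(tert-butyldimethylsilyl)oxy]-12-[2-methoxy-3-methyl-5-(triisopropylsilyloxy)phenyl]-2,6,10-trimethyldodeca-6,10-dienal | COc1c(C)cc(O[Si](C(C)C)(C(C)C)C(C)C)cc1C/C=C(\C)CC(O[Si](C)(C)C(C)(C)C)/C=C(/C)CCC[C@@H](C)C=O
F5 | step 9 | (2E,6Z,11R,13E)-5-[(tert-butyldimethylsilyl)oxy]-1-[2-methoxy-3-methyl-5-(triisopropylsilyloxy)phenyl]-3,7,11,15-tetramethyl-15-(trimethylsilyloxy)hexadeca-2,6,13-trien-12-ol | COc1c(C)cc(O[Si](C(C)C)(C(C)C)C(C)C)cc1C/C=C(\C)CC(O[Si](C)(C)C(C)(C)C)/C=C(/C)CCC[C@@H](C)C(O)/C=C/C(C)(C)O[Si](C)(C)C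
F6 | step 11 | (2E,6Z,11R,13E)-5,15-dihydroxy-1-[2-methoxy-3-methyl-5-(triisopropylsilyloxy)phenyl]-3,7,11,15-tetramethylhexadeca-2,6,13-trien-12-one | COc1c(C)cc(O[Si](C(C)C)(C(C)C)C(C)C)cc1C/C=C(\C)CC(O)/C=C(/C)CCC[C@@H](C)C(=O)/C=C/C(C)(C)O
F7 | step 11 | (2E,6Z,11R,13E)-15-hydroxy-1-[2-methoxy-3-methyl-5-(triisopropylsilyloxy)phenyl]-3,7,11,15-tetramethylhexadeca-2,6,13-triene-5,12-dione | COc1c(C)cc(O[Si](C(C)C)(C(C)C)C(C)C)cc1C/C=C(\C)CC(=O)/C=C(/C)CCC[C@@H](C)C(=O)/C=C/C(C)(C)O
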